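## Structural features

The target is a sesquiterpene coumarin ether. A 9-epi-drimane (trans-fused rings A and B, C1–C10, with C11–C15 as appendages) is joined through the C11 methylene and an ether oxygen to C7 of 6,8-dimethoxycoumarin, and O3 carries a 3-methylbutanoate. Ring B holds an enone (C6 ketone, C7=C8 alkene with CH3-12), so C5 is α and C9 is γ to the carbonyl. Three stereocentres are contiguous: C5 (H α), the quaternary C10 (CH3 β) and C9 (C11 α, H β). The fourth, C3, bears an axial α oxygen next to the C4 gem-dimethyl carbon and stands 1,4 to C10 across ring A. Fragile points are the coumarin lactone (hydride, organometallics, strong base), the isovalerate, the epimerisable C5 and C9, and the C11 aryloxide, which becomes a vinylogous β-leaving group once C9 is deprotonated. The real difficulty is the quaternary C10 between two stereogenic methines, with C11 anti to CH3-15 and on the same face as the remote O3. The key step exploits the 1,5-dicarbonyl relation C6(=O)–C5–C10–C9–C8(=O) that appears when ring B is opened at C7–C8: an acetyl group on C5 and an acetate arm on C10, both on the O3 face of ring A, are what a de Mayo sequence of an acetoacetate enol ether lays across a C5=C10 alkene when O3 is the anchor.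

## Logic of the disconnections

22 to 21: the C3–O acyl bond is cut last, because the ester would not survive the alkoxide, amide and organometallic steps. This removes one fragile group. The forward step must acylate a hindered axial alcohol under conditions too mild to enolise C5 or C9.

21 to 19 and 20: the C11–O aryl bond is cut, since 20 is a commercial phenol and its lactone is incompatible with the ring B chemistry. The molecule falls into two halves of unequal difficulty. The forward step must substitute at the primary C11 in the presence of the free C3 hydroxyl and against β-branching.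

19 to 18: the two benzyl-type groups on O3 and O11 are cut together. The demand is a non-reductive cleavage that spares the enone alkene.

18 to 17 to 16: the C8–C12 bond is cut, because a 3-methyl enone is the cross-coupling product of a β-sulfonyloxy enone and that is the O-sulfonyl derivative of a 1,3-dione. The enone is thereby traced to a 6,8-dione. The forward activation must pick the oxygen on C8 over the one on C6.

16 to 15: the C9–C11 bond is cut, because C9 is the terminal carbon of the dione dianion. This removes the C9 stereocentre and C11. The forward step needs the second deprotonation at C9 and not C5, and attack anti to CH3-15.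

15 to 13 (through 14), then 13 to 12: the C7–C8 bond is cut (Claisen), opening ring B to a ring A with an acetyl group on C5 and an acetate arm on C10. The forward step must leave C5 trans under equilibrating conditions, and O3 must be masked beforehand.

12 to 10 (through 11): C6 and C9 are reconnected and the two oxygens (O3 and O on C6) are joined through silicon, so the 1,5-dicarbonyl becomes a cyclobutanol β to the ester. The two side chains become one two-carbon unit spanning C5 and C10. The forward step needs fluoride to cleave both Si–O bonds and trigger the retro-aldol.

10 to 9: C5–C6 and C9–C10 are cut (the key [2+2]). Two rings and four stereocentres are removed, leaving a monocyclic alkene with one stereocentre. The forward step demands head-to-head regiochemistry and addition on the O3 face.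

9 to 5, 6 and 7: the two Si–O bonds are cut, giving three simple pieces. The forward step must substitute the two chlorides one after the other.

5 to 4 to 3 to 1: the C3–H bond (asymmetric reduction), the two C–CH3 bonds at C4 (double alkylation) and the ring unsaturation (Birch reduction) are removed in turn. The demand is enantiofacial control at one ketone flanked by a quaternary and a methylene carbon.

## Other disconnections considered

Alternative 1: The cut is the benzene ring of the coumarin, made last by ring expansion of the 4-alkenyl-4-methoxycyclobutenone A1. On heating, A1 would open to a dienylketene, close by six-electron electrocyclisation (C8a–C4a) and tautomerise to the pentasubstituted phenol A2.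
- In its favour: the substitution pattern of the arene is fixed by the four-membered ring, and the pericyclic cascade is thermal and well precedented. The C11–O bond is made by addition–elimination of the terpene alkoxide at an sp2 carbon, not by substitution at the β-branched C11. On that one bond it is better than the chosen plan.
- Against it here: the ring it builds is the arene of 20, which can be bought. A2 still needs the whole 9-epi-drimane with C3, C5, C9 and C10 set, so the hard half of the problem is untouched. A2 also lacks the C6 carbonyl and the pyranone ring.
- Comparison: on structure, the chosen plan brings C6 in as a carbonyl from the start, while A2 needs a late allylic oxidation beside an electron-rich arene. On mechanism, the alternative is the more predictable. On step economy it is clearly worse, since benzylic oxidation, two-carbon homologation with lactonisation, C6 oxidation, desilylation and acylation all follow A2, and the precious terpene enters early.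

Alternative 2: The cuts are C9–C10 and C7–C8 of ring B. The ring A silyloxydiene A3, with an (E)-crotonate on O3, would undergo an intramolecular Diels–Alder reaction to the bridged lactone A4.
- In its favour: one thermal, concerted step closes ring B, forms the quaternary C10, and places C11 on the O3 face at C9, which is exactly the C9 configuration of the target. It also brings in C11 (as the lactone carbonyl) and C12, so no separate C9 alkylation or C8 methylation is needed. Here it is better than the chosen plan. Both plans use O3 as the anchor for the C10 face, so on that point they are equal.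
- Against it here: the dienophile carries a β-methyl and must bond to the fully substituted diene terminus C10. The s-cis diene is twisted by the C4 gem-dimethyl group, the ester tether prefers the unproductive conformation, and the strained bridged adduct may revert at the temperature needed. After A4, the C7=C8 alkene must be introduced by dehydrogenation next to an epimerisable C9, and the lactone must be reduced without touching C6.
- Comparison: the mechanism is better understood than that of the chosen photochemical step. If the cycloaddition proceeds, the route is probably a few steps shorter. The steric demand at C10 is the point on which it is the weaker plan.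

Alternative 3: The cuts are C4–C5 and C9–C10. The acyclic (S)-epoxy triene A5, with a 2Z alkene, would bicyclise under MeAlCl2 to the 9-epi-drimenyl acetate A6.
- In its favour: rings A and B and the centres C5, C9 and C10 arise in one step from an acyclic chain, and the Z alkene translates into the axial C11. For the carbocyclic core it is by far the shortest plan and has the stronger precedent as a reaction class.
- Against it here: A6 carries a 3β (equatorial) hydroxyl, epimeric at C3 with the 3α oxygen of the target. The (R)-epoxide would give the mirror-image skeleton and not the needed diastereomer, so an inversion at the neopentyl C3 is unavoidable. A6 also lacks the C6 oxygen, so an allylic oxidation selective for C6 over C12 and C9 is needed. Termination by proton loss can give alkene regioisomers and partly cyclised material, and the C9 configuration depends on a concerted second ring closure.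
- Comparison: on step economy it is better than the chosen plan even after C3 inversion and C6 oxidation. On structure, the chosen plan sets the C3 oxygen and the C6 carbonyl directly in their final form. On mechanism, both have an uncertain selectivity at their key step.

Key step: step 5

Remark on naming: all ring and side-chain atoms carry drimane numbers (ring A = C1–C5 and C10; ring B = C5–C10; C11 on C9, C12 on C8, C15 on C10). α is the face of the C3 oxygen and β the face of the C10 methyl.

Remark on the structures: the ring A carbinol must be (R) to match the 3α oxygen of the target. The 3β-hydroxyl of A6 is the one stereochemical mismatch found. The enol ether geometry of 9 and the C9 configuration of 10 are drawn as single isomers, although both are erased in step 6.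

Step 1
Reactants: 1 4-methylanisole
Product: 3 4-methylcyclohex-3-en-1-one, via 1-methoxy-4-methylcyclohexa-1,4-diene 2 (not isolated)
Conditions: Li, NH3(l), t-BuOH, THF, −78 to −33 °C; then (CO2H)2, MeOH/H2O, rt
Reagents that add atoms: water, O
Why: Birch reduction gives the 1,4-diene with the enol ether intact, and mild enol ether hydrolysis releases the β,γ-unsaturated ketone without moving the trisubstituted alkene into conjugation; no stereocentre is formed.

Step 2
Reactants: 3 4-methylcyclohex-3-en-1-one
Product: 4 2,2,4-trimethylcyclohex-3-en-1-one
Conditions: t-BuOK (2.2 equiv), MeI (3 equiv), t-BuOH/THF, 0 °C to rt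
Reagents that add atoms: iodomethane, CI
Why: Exhaustive α-alkylation of a dienolate: C2 is both α to the carbonyl and allylic, so it is deprotonated twice in preference to C6, and dienolates alkylate at the α-carbon, which keeps the alkene at C3=C4; the quaternary C2 then blocks conjugation.

Step 3
Reactants: 4 2,2,4-trimethylcyclohex-3-en-1-one
Product: 5 (R)-2,2,4-trimethylcyclohex-3-en-1-ol
Conditions: (S)-2-methyl-CBS-oxazaborolidine (10 mol %), BH3·SMe2, THF, −20 °C; MeOH
Reagents that add atoms: none
Why: Corey–Bakshi–Shibata reduction; the quaternary flank acts as the large group and the ring methylene as the small one, so the (S)-catalyst should deliver hydride to the face that gives the (R)-carbinol, the future C3.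

Step 4
Reactants: 5 (R)-2,2,4-trimethylcyclohex-3-en-1-ol, 6 dichlorodiisopropylsilane, 7 methyl acetoacetate
Product: 9 methyl (2Z)-3-[(diisopropyl{[(1R)-2,2,4-trimethylcyclohex-3-en-1-yl]oxy}silyl)oxy]but-2-enoate, via chloro(diisopropyl)silyl ether 8 (not isolated)
Conditions: 5, i-Pr2SiCl2 (3 equiv), imidazole, CH2Cl2, 0 °C to rt, volatiles removed in vacuo; then 7, NaH, THF, 0 °C, crude 8 added, 0 °C to rt
Reagents that add atoms: none
Why: Stepwise substitution at a dichlorosilane (temporary silicon tether): the hindered alcohol reacts once with the excess dichlorosilane because the isopropyl groups slow the second substitution, and the chelated sodium enolate of the β-keto ester is then silylated on oxygen to the Z-enol ether; C3 is untouched.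

Step 5
Reactants: 9 methyl (2Z)-3-[(diisopropyl{[(1R)-2,2,4-trimethylcyclohex-3-en-1-yl]oxy}silyl)oxy]but-2-enoate
Product: 10 cyclobutane photoadduct: cyclobutane (C5, C6, C9, C10) cis-fused to ring A on the α face (H5 and CH3-15 β), C6 bearing CH3-7 and an oxygen bridged through Si(i-Pr)2 to O3 (seven-membered siloxane), C9 bearing CO2CH3 cis to the C6 oxygen
Conditions: hν (300 nm, Pyrex), acetone (solvent and triplet sensitiser), 0.005 M, degassed, 0–20 °C
Reagents that add atoms: none
Why: Proposed new method: triplet energy transfer from acetone to the β-silyloxy enoate gives a twisted enoate triplet whose oxygen-bearing carbon C6 adds to the less substituted alkene carbon C5, and the triplet 1,4-biradical (ester-stabilised at C9, tertiary at C10) closes after intersystem crossing; the closest known reaction types are the de Mayo reaction of 1,3-dioxin-4-ones with alkenes and silicon-tethered enone–alkene [2+2] photocycloadditions, the acyclic silyl enol ether of a β-keto ester being the untested chromophore. The seven-membered siloxane closes first, by 7-exo attack of C6 on C5 (C10 stays outside the new ring), and the cyclobutane closes second, by combination of the C9 and C10 radical centres. C5 and C6 are set by the tether: the C5–C6 bond can only form on the ring face that carries O3, and the siloxy oxygen must sit on the cyclobutane face turned towards C4. C10 follows from C5, because the C9 radical is held below ring A and can only reach the α lobe of the planar C10 radical, which gives the cis-fused four-membered ring and leaves CH3-15 β. C9 is not controlled and need not be, since it becomes a methylene group in step 6. The step needs head-to-head regiochemistry and α-face selectivity; both rest on the tether (the other first bond, C6–C10, would need an eight-membered ring and a secondary radical at C5) and on the isopropyl groups, which favour the folded rotamer. E/Z isomerisation of the enoate is the expected competing decay, but it only returns a reactive isomer of 9.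

Step 6
Reactants: 10 cyclobutane photoadduct
Product: 12 methyl 2-(2-acetyl-4-hydroxy-1,3,3-trimethylcyclohexyl)acetate with 3α-OH, C5 acetyl α (H5 β), C10 CH2CO2CH3 α and CH3-15 β, via desilylated cyclobutanol 11 (not isolated)
Conditions: Bu4NF (2.2 equiv), THF, 0 °C; pH 7 buffer
Reagents that add atoms: none
Why: Fluoride cleaves both Si–O bonds, and the tertiary cyclobutanolate β to the ester fragments by retro-aldol cleavage of C6–C9 (the second half of a de Mayo sequence), driven by ring strain; C6 and C9 lose their stereochemistry, C10 is untouched and C5 keeps the cis acetyl for the moment.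

Step 7
Reactants: 12 hydroxy keto ester
Product: 13 O3-benzyloxymethyl ether of 12 (same configuration)
Conditions: BnOCH2Cl, i-Pr2NEt, Bu4NI (cat.), ClCH2CH2Cl, 50 °C
Reagents that add atoms: benzyl chloromethyl ether, ClCOCc1ccccc1
Why: Acetal-type protection of the hindered axial alcohol with a reactive α-chloro ether under a non-enolising amine base; the group withstands alkoxide, amide base and organozinc and is later cleaved together with the C11 benzyl ether.

Step 8
Reactants: 13 O3-benzyloxymethyl keto ester
Product: 15 3α-(benzyloxymethoxy)-11,12-dinor-5α-drimane-6,8-dione (trans-fused, H5 α, CH3-15 β), via C5-epimerised keto ester 14 (not isolated)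
Conditions: NaOMe (3 equiv), MeOH, reflux; then 1 M HCl to pH 3, 0 °C
Reagents that add atoms: none
Why: Intramolecular Claisen (Dieckmann-type) condensation of a δ-keto ester: the methyl ketone enolate C7 acylates on C8, the only closure that gives a six-membered ring; under the reversible alkoxide conditions C5 epimerises through the C6 enolate, and the trans-fused dione enolate (H5 axial, α) is expected to accumulate as the thermodynamic sink.

Step 9
Reactants: 15 trans-fused 6,8-dione
Product: 16 11-benzyloxy-3α-(benzyloxymethoxy)-12-nor-5α-drimane-6,8-dione with C11 α (H9 β)
Conditions: LiN(i-Pr)2 (2.1 equiv), THF/DMPU, −78 to −20 °C; BnOCH2Cl (1.05 equiv), −78 °C; NH4Cl (aq); used crude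
Reagents that add atoms: benzyl chloromethyl ether, ClCOCc1ccccc1
Why: γ-Alkylation of a β-diketone dianion: the second deprotonation takes the C9 methylene and not the C5 methine between two quaternary carbons, and the terminal carbon is the most nucleophilic site; the electrophile approaches C9 anti to the axial C10 methyl, which puts C11 on the α face as the target requires.

Step 10
Reactants: 16 C9-alkylated dione
Product: 17 11-benzyloxy-3α-(benzyloxymethoxy)-6-oxo-12-nor-9-epi-drim-7-en-8-yl trifluoromethanesulfonate
Conditions: Tf2O (1.1 equiv), Et3N, CH2Cl2, −78 °C
Reagents that add atoms: trifluoromethanesulfonic anhydride, O=S(=O)(OS(=O)(=O)C(F)(F)F)C(F)(F)F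
Why: O-Sulfonylation of the 1,3-dione enolate; the oxygen on C8 is flanked in the ring plane only by H9, while the oxygen on C6 is screened by C5 and the equatorial C4 methyl, so the 8-triflate with the C6 ketone retained should form, and the weak base at low temperature leaves C5 and C9 alone.

Step 11
Reactants: 17 enol triflate
Product: 18 11-benzyloxy-3α-(benzyloxymethoxy)-9-epi-drim-7-en-6-one
Conditions: MeZnCl (2 equiv), Pd(PPh3)4 (5 mol %), THF, 0 °C to rt
Reagents that add atoms: methylzinc chloride, C[Zn]Cl
Why: Negishi cross-coupling of a β-triflyloxy enone; oxidative addition of zerovalent palladium to the electron-poor vinyl triflate is fast, methyl has no β-hydrogen, and the neutral organozinc neither enolises C5 or C9 nor adds to the enone.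

Step 12
Reactants: 18 protected enone
Product: 19 3α,11-dihydroxy-9-epi-drim-7-en-6-one
Conditions: BCl3 (6 equiv), C6HMe5 (6 equiv), CH2Cl2, −78 to −40 °C; MeOH, NaHCO3 (aq)
Reagents that add atoms: none
Why: Lewis acid ether cleavage with a cation scavenger: BCl3 cleaves the benzyl ether and the benzyloxymethyl acetal at low temperature, pentamethylbenzene traps the benzyl cations, and hydrogenolysis is avoided because of the enone alkene.

Step 13
Reactants: 19 3α,11-dihydroxy-9-epi-drim-7-en-6-one, 20 isofraxidin (7-hydroxy-6,8-dimethoxycoumarin)
Product: 21 7-[(3α-hydroxy-6-oxo-9-epi-drim-7-en-11-yl)oxy]-6,8-dimethoxycoumarin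
Conditions: PPh3, DIAD, THF, 0 °C to rt
Reagents that add atoms: none
Why: Mitsunobu etherification; only the primary C11 hydroxyl can form a reactive alkoxyphosphonium (the axial C3 hydroxyl next to the gem-dimethyl carbon is inert to substitution), and the acidic coumarin phenol is a suitable pronucleophile; substitution is at CH2, so no stereocentre is involved.

Step 14
Reactants: 21 aryl ether with free C3 hydroxyl
Product: 22 target, 7-{[3α-(3-methylbutanoyloxy)-6-oxo-9-epi-drim-7-en-11-yl]oxy}-6,8-dimethoxycoumarin (CNP0279705.1)
Conditions: i-BuCOCl, pyridine, DMAP (cat.), CH2Cl2, 0 °C to rt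
Reagents that add atoms: 3-methylbutanoyl chloride, CC(C)CC(=O)Cl
Why: DMAP-catalysed acylation of the hindered axial alcohol with retention at C3; the amine bases are too weak to enolise C5 or to expel the aryloxide from C11 through the γ-position C9.

Compound list

1 | 4-methylanisole | COc1ccc(C)cc1 | starting material
2 | 1-methoxy-4-methylcyclohexa-1,4-diene | COC1=CCC(C)=CC1 | intermediate
3 | 4-methylcyclohex-3-en-1-one | CC1=CCC(=O)CC1 | intermediate
4 | 2,2,4-trimethylcyclohex-3-en-1-one | CC1=CC(C)(C)C(=O)CC1 | intermediate
5 | (R)-2,2,4-trimethylcyclohex-3-en-1-ol | O[C@@H]1CCC(C)=CC1(C)C | intermediate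
6 | dichlorodiisopropylsilane | CC(C)[Si](Cl)(Cl)C(C)C | starting material
7 | methyl acetoacetate | COC(=O)CC(C)=O | starting material
8 | chloro(diisopropyl)silyl ether of 5 | CC(C)[Si](Cl)(C(C)C)O[C@@H]1CCC(C)=CC1(C)C | intermediate
9 | silicon-tethered (Z)-enol ether (key-step precursor) | COC(=O)/C=C(/C)O[Si](C(C)C)(C(C)C)O[C@@H]1CCC(C)=CC1(C)C | intermediate
10 | cyclobutane photoadduct | COC(=O)[C@@H]1[C@]2(C)O[Si](C(C)C)(C(C)C)O[C@@H]3CC[C@@]1(C)[C@H]2C3(C)C | intermediate
11 | desilylated cyclobutanol (3α,6-diol) | COC(=O)[C@@H]1[C@](C)(O)[C@@H]2C(C)(C)[C@H](O)CC[C@]12C | intermediate
12 | hydroxy keto ester (acetyl and acetate arm cis, α) | COC(=O)C[C@@]1(C)CC[C@@H](O)C(C)(C)[C@H]1C(C)=O | intermediate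
13 | O3-benzyloxymethyl keto ester (cis) | COC(=O)C[C@@]1(C)CC[C@@H](OCOCc2ccccc2)C(C)(C)[C@H]1C(C)=O | intermediate
14 | C5-epimerised keto ester (acetyl β, H5 α) | COC(=O)C[C@@]1(C)CC[C@@H](OCOCc2ccccc2)C(C)(C)[C@@H]1C(C)=O | intermediate
15 | 3α-(benzyloxymethoxy)-11,12-dinor-5α-drimane-6,8-dione | O=C1CC(=O)[C@H]2C(C)(C)[C@H](OCOCc3ccccc3)CC[C@]2(C)C1 | intermediate
16 | 9α-(benzyloxymethyl) dione (H9 β) | O=C1CC(=O)[C@H]2C(C)(C)[C@H](OCOCc3ccccc3)CC[C@]2(C)[C@@H]1COCc4ccccc4 | intermediate
17 | 8-triflyloxy-7-en-6-one | c1ccccc1COC[C@@H]2C(OS(=O)(=O)C(F)(F)F)=CC(=O)[C@H]3C(C)(C)[C@H](OCOCc4ccccc4)CC[C@]23C | intermediate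
18 | 11-benzyloxy-3α-(benzyloxymethoxy)-9-epi-drim-7-en-6-one | c1ccccc1COC[C@@H]2C(C)=CC(=O)[C@H]3C(C)(C)[C@H](OCOCc4ccccc4)CC[C@]23C | intermediate
19 | 3α,11-dihydroxy-9-epi-drim-7-en-6-one | OC[C@@H]1C(C)=CC(=O)[C@H]2C(C)(C)[C@H](O)CC[C@]12C | intermediate
20 | isofraxidin | COc1cc2ccc(=O)oc2c(OC)c1O | starting material
21 | 11-O-aryl ether with free 3α-OH | COc1cc2ccc(=O)oc2c(OC)c1OC[C@@H]1C(C)=CC(=O)[C@H]2C(C)(C)[C@H](O)CC[C@]12C | intermediate
22 | CNP0279705.1 | COc1cc2ccc(=O)oc2c(OC)c1OC[C@@H]1C(C)=CC(=O)[C@H]2C(C)(C)[C@H](OC(=O)CC(C)C)CC[C@]12C | target

Total step count: 14. Longest linear sequence: 14 steps (1 to 22); 6, 7 and 20 enter as bought.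

Least certain steps

Step 5 (key step, proposed new method). The most likely failure is unproductive decay of the enoate triplet: bond rotation and reversion of the 1,4-biradical may outrun closure through a seven-membered ring, and the sensitiser may add to the electron-rich alkenes instead. The fallback uses a cyclic chromophore whose intramolecular [2+2] photocycloaddition to tethered alkenes is established and which cannot relax by rotation. It sets out from 5 through 8 and comes back at 12. Chlorosilane 8 would be condensed with tetronic acid (Et3N, CH2Cl2) to the silyl tetronate F1. Direct irradiation at 254 nm should give the cyclobutane F2, with the same C5–C6 and C9–C10 bonds. Bu4NF would then trigger the same retro-aldol to the seven-membered keto lactone F3. Samarium diiodide (THF/MeOH, −78 °C) would cleave the α-acyloxy ketone bond C7–O to the keto acid F4. Me3SiCHN2 would esterify F4 to 12.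

Step 9. The likely failure is proton transfer from the alkylated monoanion to unreacted dianion, followed by β-elimination of benzyloxide across C9–C11, or over-alkylation. The fallback avoids strong base at the alkylation stage; it sets out from 15 and comes back at 16. Me3SiOTf and Et3N would convert 15 into the 6,8-bis(trimethylsilyloxy)-6,8-diene F5. Mukaiyama-type alkylation with BnOCH2Cl and ZnBr2 (cat., CH2Cl2, −78 °C) should then take place at the diene terminus C9, again anti to CH3-15, giving 16 after aqueous work-up.

Step 10. The likely failure is sulfonylation at the wrong enolate oxygen, the one on C6. The fallback turns that reactivity to account by changing the way the methyl group is introduced; it sets out from 16 and comes back at 18, replacing steps 10 and 11. O-Methylation with Me3SiCHN2 would give the 6-methoxy-6-en-8-one F6. MeLi with CeCl3 (THF, −78 °C) would add to the C8 carbonyl to give the tertiary carbinol F7. Dilute HCl would then effect the Stork–Danheiser transposition to 18.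

Step 13. The likely failure is slow substitution at the β-branched C11, so that the alkoxyphosphonium decomposes or eliminates across C9–C11 through the vinylogous enolate. The fallback separates activation from displacement; it sets out from 19 and comes back at 21. Selective mesylation of the primary hydroxyl (MsCl, Et3N, CH2Cl2, −20 °C) would give the mesylate F8. Displacement with 20 and Cs2CO3 in DMF at moderate temperature would give 21.

Further compounds

F1 | step 5 | silyl tetronate, 4-[(diisopropyl{[(1R)-2,2,4-trimethylcyclohex-3-en-1-yl]oxy}silyl)oxy]furan-2(5H)-one | O=C1OCC(O[Si](C(C)C)(C(C)C)O[C@@H]2CCC(C)=CC2(C)C)=C1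
F2 | step 5 | tetronate cyclobutane photoadduct | O=C1OC[C@]2(O[Si](C(C)C)(C(C)C)O[C@@H]3CC[C@@]4(C)[C@H]2C3(C)C)[C@H]14
F3 | step 5 | seven-membered keto lactone with free 3α-OH | O=C1C[C@@]2(C)CC[C@@H](O)C(C)(C)[C@H]2C(=O)CO1
F4 | step 5 | keto acid corresponding to 12 | OC(=O)C[C@@]1(C)CC[C@@H](O)C(C)(C)[C@H]1C(C)=O
F5 | step 9 | 6,8-bis(trimethylsilyloxy)-6,8-diene of 15 | C[Si](C)(C)OC1=CC(O[Si](C)(C)C)=C[C@@]2(C)CC[C@@H](OCOCc3ccccc3)C(C)(C)[C@H]12
F6 | step 10 | 6-methoxy-6-en-8-one from 16 | COC1=CC(=O)[C@@H](COCc2ccccc2)[C@@]3(C)CC[C@@H](OCOCc4ccccc4)C(C)(C)[C@H]13
F7 | step 10 | 8-methyl-8-hydroxy adduct of F6 (either configuration at C8) | COC1=CC(C)(O)[C@@H](COCc2ccccc2)[C@@]3(C)CC[C@@H](OCOCc4ccccc4)C(C)(C)[C@H]13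
F8 | step 13 | 11-methanesulfonate of 19 | CS(=O)(=O)OC[C@@H]1C(C)=CC(=O)[C@H]2C(C)(C)[C@H](O)CC[C@]12C
A1 | alternative 1 | 4-alkenyl-4-methoxycyclobutenone carrying the silylated drimanyl ether (either configuration at the ring sp3 carbon) | COC1=C(OC[C@@H]2C(C)=CC[C@H]3C(C)(C)[C@H](O[Si](C)(C)C(C)(C)C)CC[C@]23C)C(OC)(/C=C/CO[Si](C)(C)C(C)(C)C)C1=O
A2 | alternative 1 | 2-(silyloxymethyl)-4,6-dimethoxy-5-(drimanyloxy)phenol | COc1cc(CO[Si](C)(C)C(C)(C)C)c(O)c(OC)c1OC[C@@H]2C(C)=CC[C@H]3C(C)(C)[C@H](O[Si](C)(C)C(C)(C)C)CC[C@]23C
A3 | alternative 2 | ring A 2-silyloxydiene with (E)-crotonate on O3 | C/C=C/C(=O)O[C@@H]1CCC(C)=C(C(=C)O[Si](C)(C)C(C)(C)C)C1(C)C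
A4 | alternative 2 | bridged lactone cycloadduct | O=C1O[C@@H]2CC[C@]3(C)[C@H]1[C@@H](C)CC(O[Si](C)(C)C(C)(C)C)=C3C2(C)C
A5 | alternative 3 | (S)-10,11-epoxy-(2Z,6E)-farnesyl acetate | CC(=O)OC/C=C(/C)CC/C=C(\C)CC[C@@H]1OC1(C)C
A6 | alternative 3 | 3β-hydroxy-9-epi-drim-7-en-11-yl acetate | CC(=O)OC[C@@H]1C(C)=CC[C@H]2C(C)(C)[C@@H](O)CC[C@]12C
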